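In zeta, gamma and eta you charge 0.50 mM of electrophile with 3.00 equiv, 3.90 equiv and 5.10 equiv of nucleophile and read after 2.5 min. What you have to go on is the elm run, charged at 0.75 mM with 3 equiv.

| flask | electrophile | nucleophile | remark | time |
|---|---|---|---|---|
| elm | 0.75 mM | 3 equiv | run made earlier |  |
| zeta | 0.50 mM | 3.00 equiv |  | 2.5 min |
| gamma | 0.50 mM | 3.90 equiv |  | 2.5 min |
| eta | 0.50 mM | 5.10 equiv |  | 2.5 min |

elm run (percent of the electrophile charged)

| time / s | electrophile / % | target / % |
|---|---|---|
| 10.0 | 79.9 | 18.5 |
| 25.0 | 67.8 | 26.5 |
| 40.0 | 63.0 | 30.6 |
| 60.0 | 59.1 | 32.8 |
| 90.0 | 55.8 | 34.6 |

(standard deviation of a reading: 0.5 percentage points)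



- part of the electrophile that has reacted at the end, zeta
- part of the electrophile that has reacted at the end, gamma
- part of the electrophile that has reacted at the end, eta
- what raising the equivalents of nucleophile from its lowest to its highest value here does to the part of the electrophile that has reacted (changes below 5 percentage points count as none) (no change / it falls / it rises)

Follow the exposure, the logarithm of electrophile charged over electrophile left, which is a pseudo-first-order clock with a falling constant. In elm it reaches 0.583 at 90.0 s, and between the last two readings it gains 0.142 per unit of ln t.

A steady gain in ln t is what you expect if the nucleophile destroys itself in second order, and then exposure depends on the product [nucleophile] as charged times time. So I give each flask its elm-equivalent time, the time at which elm has the same product: 100 s for zeta, 130 s for gamma, 170 s for eta.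

Running elm's curve on to those times, I reckon 45.0%, 47.0% and 49.0% reacted.

The weak link is that slope, taken from two neighbouring readings. From 25.0 s to 90.0 s it reads 0.152, which gives 45.1% for zeta and 49.3% for eta. That gap of 4.3 percentage points between eta and zeta is smaller than the 5 points margin, so I commit to no change.

The forecast differs: 41%, 46%, 51.5%, and it rises, weighing a reversible addition against “Nucleophile destroying itself in second order”.

The flasks give 44.6%, 49.0% and 53.3%: it rises, by 8.6 points.

    electrophile + nucleophile → acid set free + target (k = 16.1 /M/s)
    nucleophile + acid set free ⇌ protonated nucleophile, settled at all times (K = 9.90 × 10⁵ /M)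
    nucleophile + target → over-reaction product (k = 13.5 /M/s)
    acid set free → by-product carried off (k = 0.0124 /s)
    2 nucleophile → homo dimer (k = 23.7 /M/s)

In gamma at 0.108 min, nucleophile goes to homo dimer 7.7 times as fast as into making target. The half-life of electrophile by that making step in gamma lengthens from 0.64 min then to 14 min at 2.50 min, long against the run. The elm-equivalent time 100 s served zeta, 45.1% against 44.6%, but 170 s gave less than eta reached, 49.3% against 53.3%, so the forecast's trend stood and mine did not.

Gamma read at 40 s has an elm-equivalent time of 34.7 s, which gives 35.5% reacted; the flask gives 36.6%.

The readings were computed with constants of no real substance, noise included.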